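**Strategy**

Everything rests on the bond between the bridging CH2 and the one aromatic carbon of the phloroglucinol ring that lies between its two free hydroxyls. The key step unmasks, from the dimethylaminomethyl (Mannich) derivative of propionylfilicinic acid, a 4-methylidene cyclohexenetrione and lets the pentasubstituted phenol add through its only free ring carbon. It exploits two features: the CH2 hangs on the filicinic-ring carbon flanked by the two enolized carbonyl carbons (C3–OH and C5–OH), so the derived methylidene is a doubly activated, quinone-methide-like acceptor; and the aromatic carbon concerned is the sole unsubstituted, doubly ortho-hydroxylated position, so no regiochemical choice exists. Both halves come from commercial phloroglucinols.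

Key step: step 7

Remark on the chemistry: the target has no stereocenter. Its non-aromatic ring is an enolized cyclohexanetrione, written throughout as the tautomer of the target SMILES (C1 ring C=O, C2 propanoyl carbon, C3 and C5 enolic C–OH, C4 the carbon between them, C6 CMe2).

**Route**

Step 1
Reactants: 1 flopropione, 1-(2,4,6-trihydroxyphenyl)propan-1-one
Product: 2 propionylfilicinic acid, 3,5-dihydroxy-6,6-dimethyl-2-propanoylcyclohexa-2,4-dien-1-one
Conditions: NaOMe (3.2 equiv), MeI (2.2 equiv), MeOH, 0 °C to rt; then 1 M HCl
Reagents that add atoms: methyl iodide, CI
Why: Dearomative double C-methylation of the phloroglucinol polyanion (the classical route to acylfilicinic acids): the first methyl makes its ring carbon the most electron-rich site, so the second should enter at the same carbon and leave the enolized 6,6-dimethyl trione, to be separated from under- and over-methylated material by chromatography.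

Step 2
Reactants: 2 propionylfilicinic acid
Product: 3 Mannich base, 4-[(dimethylamino)methyl]-3,5-dihydroxy-6,6-dimethyl-2-propanoylcyclohexa-2,4-dien-1-one (zwitterionic; drawn as neutral amine and enol)
Conditions: Me2N+=CH2 I− (1.1 equiv), Et3N (1.0 equiv), CH2Cl2, −20 to 0 °C; kept cold and used promptly
Reagents that add atoms: N,N-dimethylmethyleneiminium iodide (Eschenmoser's salt), C=[N+](C)C.[I-]
Why: Mannich reaction of the triethylammonium enolate with a preformed iminium ion at C4, the only ring carbon still carrying hydrogen; the absence of free formaldehyde, the slight excess of iminium salt and the low temperature should keep 2 from intercepting its own Mannich base as the symmetrical methylene-bis dimer.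

Step 3
Reactants: 4 2-methylphloroglucinol, 2-methylbenzene-1,3,5-triol
Product: 5 1-(2,4,6-trihydroxy-3-methylphenyl)butan-1-one
Conditions: butanoyl chloride (1.05 equiv), AlCl3 (3 equiv), PhNO2/CH2Cl2, 0 °C to rt; ice/HCl work-up
Reagents that add atoms: butanoyl chloride, CCCC(=O)Cl
Why: Friedel–Crafts acylation of the electron-rich triol at one of its two equivalent free ring carbons; the ketone formed is deactivated and chelated to aluminium, which should hold the reaction at monoacylation.

Step 4
Reactants: 5 1-(2,4,6-trihydroxy-3-methylphenyl)butan-1-one
Product: 6 1-[2-hydroxy-4,6-bis(methoxymethoxy)-3-methylphenyl]butan-1-one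
Conditions: MOMCl (2.1 equiv), i-Pr2NEt (2.5 equiv), CH2Cl2, 0 °C
Reagents that add atoms: chloromethyl methyl ether, COCCl
Why: Selective Williamson-type O-alkylation: the hydroxyl para to the ketone (not hydrogen-bonded, most acidic) and then the less hindered ortho hydroxyl at C6 should be etherified, while the C2 hydroxyl, wedged between the acyl and C-methyl groups and locked in the hydrogen bond to the ketone, should stay free, in line with the expected course of partial alkylation of 3-methylphloroacylphenones.

Step 5
Reactants: 6 1-[2-hydroxy-4,6-bis(methoxymethoxy)-3-methylphenyl]butan-1-one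
Product: 7 1-[2-methoxy-4,6-bis(methoxymethoxy)-3-methylphenyl]butan-1-one
Conditions: MeI (3 equiv), K2CO3 (3 equiv), DMF, 40 °C
Reagents that add atoms: methyl iodide, CI
Why: Williamson O-methylation of the remaining chelated phenol under polar aprotic conditions, where O-methylation of the phenoxide is strongly favored over C-methylation and the acetal protecting groups are inert to base.

Step 6
Reactants: 7 1-[2-methoxy-4,6-bis(methoxymethoxy)-3-methylphenyl]butan-1-one
Product: 8 1-(4,6-dihydroxy-2-methoxy-3-methylphenyl)butan-1-one
Conditions: 3 M HCl (cat.), MeOH, 50 °C, dilute
Reagents that add atoms: none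
Why: Acid-catalysed acetal cleavage (transacetalization to dimethoxymethane) should free both phenols; the aryl methyl ether and the ketone are stable, and the large excess of methanol traps the methoxymethyl cation before it can attack the free ring carbon.

Step 7
Reactants: 3 Mannich base of propionylfilicinic acid; 8 1-(4,6-dihydroxy-2-methoxy-3-methylphenyl)butan-1-one
Product: 10 Aspidin PB, via methylidene trione 9 (not isolated)
Conditions: 8 (1.2 equiv), 1,4-dioxane, 80 °C, N2 stream; then 1 M HCl
Reagents that add atoms: none
Why: On warming, zwitterionic 3 should lose dimethylamine by an E1cB retro-Mannich elimination to give the cross-conjugated 4-methylidene trione 9, an ortho-quinone-methide-like acceptor whose exocyclic CH2 is activated by both flanking ring carbonyls. The only unsubstituted carbon of phenol 8 (C5, ortho to both free hydroxyls) adds to this CH2 in a Friedel–Crafts-type conjugate addition, and tautomerization restores the aromatic ring and the enolized trione. The closest known reaction type is the alkylation of phenols and acylphloroglucinols by 2-methylene-1,3-diones released from their Mannich bases, the biomimetic quinone-methide coupling of methylene-bridged acylphloroglucinols. No ring is closed and no stereocenter is formed. The step needs cross- over homo-coupling and C- over O-alkylation: the one-carbon unit is installed on the filicinic partner only, each partner has a single reactive carbon, O-adducts are reversible Michael adducts that return to 9, and the mild, base-poor medium should disfavor retro-Michael exchange of the bridge.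

**Compound list**

1 | flopropione, 1-(2,4,6-trihydroxyphenyl)propan-1-one | CCC(=O)c1c(O)cc(O)cc1O | starting material
2 | propionylfilicinic acid, 3,5-dihydroxy-6,6-dimethyl-2-propanoylcyclohexa-2,4-dien-1-one | CCC(=O)C1=C(O)C=C(O)C(C)(C)C1=O | intermediate
3 | 4-[(dimethylamino)methyl]-3,5-dihydroxy-6,6-dimethyl-2-propanoylcyclohexa-2,4-dien-1-one | CCC(=O)C1=C(O)C(CN(C)C)=C(O)C(C)(C)C1=O | intermediate
4 | 2-methylphloroglucinol, 2-methylbenzene-1,3,5-triol | Cc1c(O)cc(O)cc1O | starting material
5 | 1-(2,4,6-trihydroxy-3-methylphenyl)butan-1-one | CCCC(=O)c1c(O)cc(O)c(C)c1O | intermediate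
6 | 1-[2-hydroxy-4,6-bis(methoxymethoxy)-3-methylphenyl]butan-1-one | CCCC(=O)c1c(OCOC)cc(OCOC)c(C)c1O | intermediate
7 | 1-[2-methoxy-4,6-bis(methoxymethoxy)-3-methylphenyl]butan-1-one | CCCC(=O)c1c(OCOC)cc(OCOC)c(C)c1OC | intermediate
8 | 1-(4,6-dihydroxy-2-methoxy-3-methylphenyl)butan-1-one | CCCC(=O)c1c(O)cc(O)c(C)c1OC | intermediate
9 | 3-hydroxy-6,6-dimethyl-4-methylidene-2-propanoylcyclohex-2-ene-1,5-dione | C=C1C(=O)C(C)(C)C(=O)C(C(=O)CC)=C1O | intermediate
10 | Aspidin PB, 4-[(3-butanoyl-2,6-dihydroxy-4-methoxy-5-methylphenyl)methyl]-3,5-dihydroxy-6,6-dimethyl-2-propanoylcyclohexa-2,4-dien-1-one | CCCC(=O)c1c(O)c(CC2=C(O)C(C)(C)C(=O)C(C(=O)CC)=C2O)c(O)c(C)c1OC | target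

**Step count**

Total: 7 steps. Longest linear sequence: 5 steps (steps 3 to 7, from 4); the other branch is steps 1 and 2, from 1.

**Steps most likely to fail**

Step 7. The methylidene trione 9 may be consumed by self-condensation (hetero-Diels–Alder dimerization), or the bridge may exchange by retro-Michael cleavage under the amine released, giving the two symmetrical dimers. The fallback reverses the polarity of the one-carbon unit. It sets out from 8, which is aminomethylated at its free ring carbon with Eschenmoser's salt to give the phenolic Mannich base 1-{3-[(dimethylamino)methyl]-2,4-dihydroxy-6-methoxy-5-methylphenyl}butan-1-one F1. Heating F1 with 2 in toluene should release an aromatic ortho-quinone methide, because the acidic enol of 2 protonates the amine and triggers loss of dimethylamine. The strongly nucleophilic C4 of 2 captures it at once, and the fallback comes back to the route at 10.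

Step 4. The second methoxymethylation may fail to discriminate between the two hydroxyls that flank the ketone, giving a mixture of regioisomeric bis-ethers. The fallback fixes the regiochemistry with a traceless carboxyl group and sets out from 4.
- Kolbe–Schmitt carboxylation (KHCO3, CO2, H2O, 60 °C) gives 2,4,6-trihydroxy-3-methylbenzoic acid F2.
- MeI (2 equiv), K2CO3, DMF methylates the carboxylate and the hydroxyl para to it, the most acidic one and the one least engaged in hydrogen bonding to the ester, giving methyl 2,6-dihydroxy-4-methoxy-3-methylbenzoate F3. The ester blocks the future bridge carbon.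
- Friedel–Crafts acylation with butanoyl chloride and TiCl4 in CH2Cl2 can then occur only at the one remaining ring carbon, giving methyl 3-butanoyl-2,6-dihydroxy-4-methoxy-5-methylbenzoate F4.
- Saponification (aqueous NaOH) and acidification with warming decarboxylates the 2,6-dihydroxybenzoic acid, and the fallback comes back to the route at 8.

Step 1. Statistical under- and over-methylation (mono-, 3,5-di-, tri- and tetra-C-methyl products) may erode the supply of 2. The fallback brings the first C-methyl in with the aromatic starting material, so only one dearomatizing alkylation remains. It sets out from 4, which is acylated with propanoyl chloride and AlCl3 to 1-(2,4,6-trihydroxy-3-methylphenyl)propan-1-one F5. A single C-methylation (MeI 1.1 equiv, NaOMe, MeOH) at the already methylated, most electron-rich ring carbon then comes back to the route at 2.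

**Further compounds**

F1 | step 7 | 1-{3-[(dimethylamino)methyl]-2,4-dihydroxy-6-methoxy-5-methylphenyl}butan-1-one | CCCC(=O)c1c(O)c(CN(C)C)c(O)c(C)c1OC
F2 | step 4 | 2,4,6-trihydroxy-3-methylbenzoic acid | Cc1c(O)cc(O)c(C(=O)O)c1O
F3 | step 4 | methyl 2,6-dihydroxy-4-methoxy-3-methylbenzoate | COC(=O)c1c(O)cc(OC)c(C)c1O
F4 | step 4 | methyl 3-butanoyl-2,6-dihydroxy-4-methoxy-5-methylbenzoate | CCCC(=O)c1c(O)c(C(=O)OC)c(O)c(C)c1OC
F5 | step 1 | 1-(2,4,6-trihydroxy-3-methylphenyl)propan-1-one | CCC(=O)c1c(O)cc(O)c(C)c1O
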